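Out of 1.90 M of substrate and 1.33 M of reagent, I want to know how much ends as intermediate A and how much as product.

substrate 1.9 M; reagent 0.700 equiv; time 50 min

    substrate + reagent ⇌ intermediate A (K1 = 22 L mol⁻¹, k1 = 0.038 L mol⁻¹ s⁻¹)
    substrate ⇌ intermediate B (K2 = 1.8, k2 = 0.036 s⁻¹)
    intermediate B ⇌ product (K3 = 9.2, k3 = 0.030 s⁻¹)

1. at 50 min, what has stopped the reaction, if anything has (forward and back rates have come level / it is still moving / the reagent has run out first / all of the substrate has reacted)
2. conversion of substrate at 50 min
3. amount of product at 50 min, in percent of the substrate charged
4. amount of intermediate A at 50 min, in percent of the substrate charged
5. amount of intermediate B at 50 min, in percent of the substrate charged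

- what has gone from substrate into another species counts as reacted, even if it can come back
- the reaction counts as stopped when no species that holds the substrate changes by six tenths of a point or more over the second half of the time
- run time (flask): 50 min

I climb this flask by half-lives, each step taken alone. The relaxation half-life of substrate and intermediate B is 0.206 min, the forward half-life of substrate by the first step, with the concentrations as charged, is 0.23 min, and the relaxation half-life of intermediate B and product is 0.347 min, each short against 50 min . At the start, counting forward rates alone, the second step uses substrate at 0.71 times the rate of the first.

The next rung is the return of intermediate A, whose back arrow, taken alone, has a half-life of 6.69 min. That is longer than the lower rungs, yet 50 min holds 7.47 of them. So I expect thermodynamic control at the end, with forward and back rates level.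

At equilibrium, the ratio of intermediate A to product is the first constant times free reagent, over the second and third constants multiplied. The symmetric case is therefore my zero: the balance concentration, the free reagent at which intermediate A and product hold equal amounts at equilibrium, 0.753 M. At equilibrium, above it intermediate A leads, and below it product leads.

The charge of reagent stands above the balance, but binding consumes reagent. The unbound forms total 19.4 times the free substrate, and the quadratic from both charges gives 0.753 M of intermediate A. That leaves 0.577 M of free reagent, below the balance. I commit to conversion 96.9%, product 51.7%, intermediate A 39.6% and intermediate B 5.61%.

The forecast says forward and back rates have come level, with conversion 96.9%, product 51.6%, intermediate A 39.6% and intermediate B 5.6%, on the ground that “the flask sits at equilibrium with reagent still left”. It stands on the same kind of balance as mine, and our figures for product differ in the last digit.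

The simulation gives forward and back rates have come level, with conversion 96.9%, product 51.6%, intermediate A 39.6% and intermediate B 5.61%. In this flask 43% of the charged reagent is still there at 50.0 min, which is 0.577 M. Against the balance concentration that stands at 0.766, and intermediate A over product reads 0.767.

Now take the same flask with 1.20 equiv of reagent. The same quadratic gives 1.09 M of intermediate A and 1.19 M of free reagent, which is 1.58 balance concentrations, so intermediate A should lead with 57.5% against 36.4% of product. That neighbour computes to 57.5% of intermediate A and 36.4% of product, and with the substrate and the time held, the two hold the same at 0.857 equiv of reagent.

The constants were drawn at random within sensible limits; the rest is arithmetic.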